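The tetracyclic depsidone lactol is built around a photo-Wolff benzannulation that assembles ring B, followed by lactone closure and a late, catalyst-controlled setting of the lactol centre.

Everything rests on disconnecting ring B (numbering of isobenzofuro[4,5-b][1,4]benzodioxepine). C5a (lactone oxygen O6), C5 (methyl) and C4 (hydroxyl) are contiguous, the pattern left when the C=O carbon of a vinylketene bonds to the methyl-bearing carbon of 1-(triisopropylsiloxy)propyne. C5a, C3a, C12b and C12a come from an aryloxyvinyl α-diazo-β-keto ester that already holds ring A through ether oxygen O12; C5 and C4 are the alkyne carbons. Irradiating this precursor with the alkyne runs Wolff rearrangement, [2+2] addition, 4π opening and 6π closure in one operation, making four C–C bonds and the complete hexasubstituted ring B. Lactonisation of the seco acid and late setting of lactol carbon C1 finish the route.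

Key step: step 10

Assumption: the only stereocentre (C1) is a hemiacetal carbon that can racemise through the ring-opened formyl acid; it is fixed as an ester and released only in the last, neutral step, and the free lactol is assumed to keep its configuration during neutral, aprotic isolation.

Remark on the design: ring A carries its carboxyl as a benzyl ester, so that the seven-membered lactone is closed from the free acid under mild conditions. Closure by phenoxide attack on a methyl ester would be uphill and could trigger Smiles rearrangement of the 2-hydroxydiaryl ether. The geometry of the aryloxyvinyl group is immaterial, because that carbon becomes aromatic.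

Step 1
Reactants: 1 methyl acetoacetate
Product: 2 methyl 2-diazo-3-oxobutanoate
Conditions: p-ABSA, Et3N, MeCN, 0 °C to rt
Reagents that add atoms: 4-acetamidobenzenesulfonyl azide (p-ABSA), CC(=O)Nc1ccc(cc1)S(=O)(=O)N=[N+]=[N-]
Why: Regitz diazo transfer to the doubly activated methylene of a β-keto ester is a standard, reliable reaction.

Step 2
Reactants: 2 methyl 2-diazo-3-oxobutanoate
Product: 3 methyl 3-[(tert-butyldimethylsilyl)oxy]-2-diazobut-3-enoate
Conditions: TBSOTf, Et3N, CH2Cl2, 0 °C
Reagents that add atoms: tert-butyldimethylsilyl triflate, CC(C)(C)[Si](C)(C)OS(=O)(=O)C(F)(F)F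
Why: Soft enolisation (silyl enol ether formation) of the acetyl group with a silyl triflate and amine base leaves the acceptor-stabilised diazo group untouched.

Step 3
Reactants: 3 methyl 3-[(tert-butyldimethylsilyl)oxy]-2-diazobut-3-enoate; 4 trimethyl orthoformate
Product: 5 methyl 2-diazo-5,5-dimethoxy-3-oxopentanoate
Conditions: TMSOTf (10 mol%), CH2Cl2, −78 °C; pyridine quench
Reagents that add atoms: none
Why: In this Mukaiyama-type addition the silyl triflate ionises the orthoformate to a dimethoxycarbenium ion, which the terminal CH2 of the silyl enol ether captures at −78 °C, where loss of methanol from the β-keto acetal is slow.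

Step 4
Reactants: 5 methyl 2-diazo-5,5-dimethoxy-3-oxopentanoate; 6 2,2,2-trifluoroethyl formate
Product: 9 methyl (4Z)-2-diazo-4-(dimethoxymethyl)-3-oxo-5-(tosyloxy)pent-4-enoate, via lithium enolate 7 (not isolated), via lithium formyl enolate 8 (not isolated)
Conditions: LiHMDS, THF, −78 °C; 6, −78 °C; then TsCl, N-methylimidazole (cat.), −78 to 0 °C
Reagents that add atoms: p-toluenesulfonyl chloride, Cc1ccc(cc1)S(Cl)(=O)=O
Why: Crossed Claisen formylation of the kinetic lithium enolate with the reactive trifluoroethyl formate at −78 °C should outrun β-elimination of methoxide, and the chelated formyl enolate is then O-sulfonylated at the less hindered aldehyde oxygen (enol tosylate formation), so the acidic hydroxymethylene ketone is never isolated.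

Step 5
Reactants: 10 atraric acid (methyl 2,4-dihydroxy-3,6-dimethylbenzoate)
Product: 11 methyl 2-hydroxy-4-methoxy-3,6-dimethylbenzoate
Conditions: MeI (1.05 equiv), K2CO3, acetone, rt
Reagents that add atoms: iodomethane, CI
Why: Williamson methylation is selective for the 4-OH because the 2-OH is hydrogen-bonded to the ester carbonyl and flanked by two substituents.

Step 6
Reactants: 11 methyl 2-hydroxy-4-methoxy-3,6-dimethylbenzoate
Product: 12 2-hydroxy-4-methoxy-3,6-dimethylbenzoic acid
Conditions: KOH, DMSO/H2O, 90 °C; then aq. HCl, 0 °C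
Reagents that add atoms: potassium hydroxide, [K+].[OH-]
Why: Saponification of the hindered salicylate ester needs forcing basic conditions, and cold acidification should avoid decarboxylation of the salicylic acid.

Step 7
Reactants: 12 2-hydroxy-4-methoxy-3,6-dimethylbenzoic acid
Product: 13 benzyl 2-hydroxy-4-methoxy-3,6-dimethylbenzoate
Conditions: BnBr, KHCO3, DMF, rt
Reagents that add atoms: benzyl bromide, BrCc1ccccc1
Why: Carboxylate O-alkylation with bicarbonate as base leaves the chelated phenol unalkylated and is the usual entry to benzyl esters of orsellinate-type acids.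

Step 8
Reactants: 9 methyl (4Z)-2-diazo-4-(dimethoxymethyl)-3-oxo-5-(tosyloxy)pent-4-enoate; 13 benzyl 2-hydroxy-4-methoxy-3,6-dimethylbenzoate
Product: 14 methyl (4E)-5-[2-(benzyloxycarbonyl)-5-methoxy-3,6-dimethylphenoxy]-2-diazo-4-(dimethoxymethyl)-3-oxopent-4-enoate
Conditions: Cs2CO3, MeCN, 0 °C to rt
Reagents that add atoms: none
Why: In this nucleophilic vinylic substitution (addition–elimination) the caesium phenoxide adds to the unhindered β-CH of the doubly activated enone and expels tosylate; the (E)-isomer is expected to predominate, and either geometry would serve in step 10.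

Step 9
Reactants: 15 ethyl acetate; 16 dibromomethane
Product: 19 triisopropyl(prop-1-yn-1-yloxy)silane, via dibromo enolate 17 (not isolated), via lithium ynolate 18 (not isolated)
Conditions: LiTMP, THF, −78 °C; then LiHMDS; n-BuLi, −78 °C to rt; TIPSCl, −78 °C to rt
Reagents that add atoms: triisopropylsilyl chloride, CC(C)[Si](Cl)(C(C)C)C(C)C
Why: In the Kowalski ester homologation, addition of dibromomethyllithium, enolate formation, bromine–lithium exchange and 1,2-shift give the ynolate, which the bulky silyl chloride traps on oxygen.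

Step 10
Reactants: 14 methyl (4E)-5-[2-(benzyloxycarbonyl)-5-methoxy-3,6-dimethylphenoxy]-2-diazo-4-(dimethoxymethyl)-3-oxopent-4-enoate; 19 triisopropyl(prop-1-yn-1-yloxy)silane
Product: 24 benzyl 2-[2-(dimethoxymethyl)-6-hydroxy-3-(methoxycarbonyl)-5-methyl-4-(triisopropylsilyloxy)phenoxy]-4-methoxy-3,6-dimethylbenzoate, via vinylketene 20 (not isolated), via vinylcyclobutenone 21 (not isolated), via dienylketene 22 (not isolated), via cyclohexadienone 23 (not isolated)
Conditions: hν (medium-pressure Hg lamp, Pyrex, λ > 300 nm), 19 (2.5 equiv), degassed ClCH2CH2Cl (0.02 M), rt; then 80 °C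
Reagents that add atoms: none
Why: Light expels N2 from the diazo keto ester and the alkenyl group migrates from the ketone carbon to the diazo carbon (Wolff rearrangement, alkenyl in preference to methoxy), giving the ester-substituted vinylketene 20. The nucleophilic methyl-bearing carbon of the siloxyalkyne attacks the ketene carbonyl carbon and closure gives cyclobutenone 21 (polar [2+2]); on warming, 4π electrocyclic opening gives dienylketene 22, whose thermal disrotatory 6π electrocyclisation joins the ketene carbon to the aryloxy-bearing vinyl carbon and so closes the six-membered ring B as cyclohexadienone 23, which enolises to the phenol. This is the diazo ketone (photochemical) variant of the Danheiser benzannulation with a siloxyalkyne. The four new bonds are C3a–C12b (migration), C5a–C5 and C4–C3a ([2+2]) and C12a–C5a (6π), and no stereocentre survives because the sp3 centres of 21 and 23 are erased on aromatisation. The step needs regioselectivity in the [2+2] (hydroxyl, methyl, silyloxy in sequence), which the polarisation of the ynol ether secures, and chemoselectivity for [2+2] over hetero-[4+2] of the acylketene, which is favoured because the only heterodiene carbonyl is a poorly reactive ester and the alkyne is in excess. If the vinylketene first closes to its own cyclobutenone, heating at 80 °C should reopen it into the same sequence.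

Step 11
Reactants: 24 benzyl 2-[2-(dimethoxymethyl)-6-hydroxy-3-(methoxycarbonyl)-5-methyl-4-(triisopropylsilyloxy)phenoxy]-4-methoxy-3,6-dimethylbenzoate
Product: 25 2-[2-(dimethoxymethyl)-6-hydroxy-3-(methoxycarbonyl)-5-methyl-4-(triisopropylsilyloxy)phenoxy]-4-methoxy-3,6-dimethylbenzoic acid
Conditions: H2 (1 atm), 10% Pd/C, EtOAc, rt
Reagents that add atoms: none
Why: Hydrogenolysis of the benzyl ester over palladium is selective, since aryl ethers, the silyl ether, the acetal and the methyl ester are inert under neutral conditions.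

Step 12
Reactants: 25 2-[2-(dimethoxymethyl)-6-hydroxy-3-(methoxycarbonyl)-5-methyl-4-(triisopropylsilyloxy)phenoxy]-4-methoxy-3,6-dimethylbenzoic acid
Product: 26 methyl 6-(dimethoxymethyl)-3-methoxy-1,4,9-trimethyl-11-oxo-8-(triisopropylsilyloxy)-11H-dibenzo[b,e][1,4]dioxepine-7-carboxylate
Conditions: EDC·HCl, DMAP, CH2Cl2 (0.005 M), 0 °C to rt
Reagents that add atoms: none
Why: Carbodiimide/DMAP lactonisation (Steglich esterification, intramolecular) of the hydroxy acid at high dilution is the established closure of the seven-membered depsidone ring, and its mild non-basic conditions avoid Smiles rearrangement.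

Step 13
Reactants: 26 methyl 6-(dimethoxymethyl)-3-methoxy-1,4,9-trimethyl-11-oxo-8-(triisopropylsilyloxy)-11H-dibenzo[b,e][1,4]dioxepine-7-carboxylate
Product: 28 rac-1-hydroxy-10-methoxy-5,8,11-trimethyl-4-(triisopropylsilyloxy)-1H-isobenzofuro[4,5-b][1,4]benzodioxepine-3,7-dione, via aldehyde ester 27 (not isolated)
Conditions: 1 M HCl, THF, 45 °C
Reagents that add atoms: water, O
Why: Acid-catalysed acetal hydrolysis unveils the aldehyde, whose hydrate attacks the neighbouring methyl ester (anchimerically assisted ester cleavage) to give the 3-hydroxyphthalide as the racemate, while the aryl silyl ether and the depsidone lactone tolerate aqueous acid.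

Step 14
Reactants: 28 rac-1-hydroxy-10-methoxy-5,8,11-trimethyl-4-(triisopropylsilyloxy)-1H-isobenzofuro[4,5-b][1,4]benzodioxepine-3,7-dione
Product: 29 (1R)-1-acetoxy-10-methoxy-5,8,11-trimethyl-4-(triisopropylsilyloxy)-1H-isobenzofuro[4,5-b][1,4]benzodioxepine-3,7-dione
Conditions: Ac2O, chiral binaphthyl-based 4-(dialkylamino)pyridine catalyst (5 mol%, antipode giving the (R)-acetate), Et3N, CHCl3, −40 °C
Reagents that add atoms: acetic anhydride, CC(=O)OC(C)=O
Why: In this acylative dynamic kinetic resolution of a 3-hydroxyphthalide the lactol enantiomers interconvert through the ring-opened formyl carboxylate under Et3N while the chiral acylpyridinium acetylates one of them preferentially, so the catalyst (antipode chosen in a pilot run, configuration to be confirmed) sets C1, which is then fixed as the pseudo-ester.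

Step 15
Reactants: 29 (1R)-1-acetoxy-10-methoxy-5,8,11-trimethyl-4-(triisopropylsilyloxy)-1H-isobenzofuro[4,5-b][1,4]benzodioxepine-3,7-dione
Product: 30 (1R)-1-acetoxy-4-hydroxy-10-methoxy-5,8,11-trimethyl-1H-isobenzofuro[4,5-b][1,4]benzodioxepine-3,7-dione
Conditions: Et3N·3HF, THF, rt
Reagents that add atoms: none
Why: Fluoride-mediated desilylation of the aryl silyl ether, activated by the ortho carbonyl, should proceed with this near-neutral reagent without ionising the acylal centre or opening the depsidone lactone.

Step 16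
Reactants: 30 (1R)-1-acetoxy-4-hydroxy-10-methoxy-5,8,11-trimethyl-1H-isobenzofuro[4,5-b][1,4]benzodioxepine-3,7-dione
Product: 31 (1R)-1,4-dihydroxy-10-methoxy-5,8,11-trimethyl-1H-isobenzofuro[4,5-b][1,4]benzodioxepine-3,7-dione
Conditions: immobilised Candida antarctica lipase B, n-BuOH, MTBE, 30 °C
Reagents that add atoms: none
Why: Lipase-catalysed transesterification cleaves only the acyl C–O bond, so C1 keeps its configuration, and the enzyme releases the neutral lactol in an aprotic medium without passing through its ring-opening anion.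

Compound list
1 | methyl acetoacetate | CC(=O)CC(=O)OC | starting material
2 | methyl 2-diazo-3-oxobutanoate | CC(=O)C(=[N+]=[N-])C(=O)OC | intermediate
3 | methyl 3-[(tert-butyldimethylsilyl)oxy]-2-diazobut-3-enoate | C=C(O[Si](C)(C)C(C)(C)C)C(=[N+]=[N-])C(=O)OC | intermediate
4 | trimethyl orthoformate | COC(OC)OC | starting material
5 | methyl 2-diazo-5,5-dimethoxy-3-oxopentanoate | COC(OC)CC(=O)C(=[N+]=[N-])C(=O)OC | intermediate
6 | 2,2,2-trifluoroethyl formate | O=COCC(F)(F)F | starting material
7 | lithium 2-diazo-1,5,5-trimethoxy-1-oxopent-3-en-3-olate (lithium enolate of 5, enolate geometry not defined) | COC(OC)C=C([O-])C(=[N+]=[N-])C(=O)OC.[Li+] | intermediate (not isolated)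
8 | lithium (1Z)-4-diazo-2-(dimethoxymethyl)-5-methoxy-3,5-dioxopent-1-en-1-olate (chelated formyl enolate) | COC(=O)C(=[N+]=[N-])C(=O)/C(=C\[O-])C(OC)OC.[Li+] | intermediate (not isolated)
9 | methyl (4Z)-2-diazo-4-(dimethoxymethyl)-3-oxo-5-(tosyloxy)pent-4-enoate | COC(=O)C(=[N+]=[N-])C(=O)/C(=C\OS(=O)(=O)c1ccc(C)cc1)C(OC)OC | intermediate
10 | atraric acid (methyl 2,4-dihydroxy-3,6-dimethylbenzoate) | COC(=O)c1c(C)cc(O)c(C)c1O | starting material
11 | methyl 2-hydroxy-4-methoxy-3,6-dimethylbenzoate | COC(=O)c1c(C)cc(OC)c(C)c1O | intermediate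
12 | 2-hydroxy-4-methoxy-3,6-dimethylbenzoic acid | OC(=O)c1c(C)cc(OC)c(C)c1O | intermediate
13 | benzyl 2-hydroxy-4-methoxy-3,6-dimethylbenzoate | O=C(OCc1ccccc1)c1c(C)cc(OC)c(C)c1O | intermediate
14 | methyl (4E)-5-[2-(benzyloxycarbonyl)-5-methoxy-3,6-dimethylphenoxy]-2-diazo-4-(dimethoxymethyl)-3-oxopent-4-enoate (aryloxy trans to the ketone carbonyl) | COC(=O)C(=[N+]=[N-])C(=O)/C(=C/Oc1c(C)c(OC)cc(C)c1C(=O)OCc1ccccc1)C(OC)OC | intermediate (key-step precursor)
15 | ethyl acetate | CCOC(C)=O | starting material
16 | dibromomethane | BrCBr | starting material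
17 | lithium 1,1-dibromoprop-1-en-2-olate | CC([O-])=C(Br)Br.[Li+] | intermediate (not isolated)
18 | lithium prop-1-yn-1-olate | CC#C[O-].[Li+] | intermediate (not isolated)
19 | triisopropyl(prop-1-yn-1-yloxy)silane, i.e. 1-(triisopropylsiloxy)propyne | CC#CO[Si](C(C)C)(C(C)C)C(C)C | intermediate
20 | ester-substituted vinylketene: methyl (3Z)-4-aryloxy-2-carbonyl-3-(dimethoxymethyl)but-3-enoate, aryl = 2-(benzyloxycarbonyl)-5-methoxy-3,6-dimethylphenyl | COC(=O)C(=C=O)/C(=C/Oc1c(C)c(OC)cc(C)c1C(=O)OCc1ccccc1)C(OC)OC | intermediate (not isolated)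
21 | racemic 4-alkenylcyclobutenone: methyl 1-[(Z)-2-aryloxy-1-(dimethoxymethyl)ethenyl]-3-methyl-4-oxo-2-(triisopropylsilyloxy)cyclobut-2-ene-1-carboxylate | CC1=C(O[Si](C(C)C)(C(C)C)C(C)C)C(C(=O)OC)(C1=O)/C(=C/Oc1c(C)c(OC)cc(C)c1C(=O)OCc1ccccc1)C(OC)OC | intermediate (not isolated)
22 | dienylketene O=C=C(Me)–C(OTIPS)=C(CO2Me)–C(CH(OMe)2)=CH–OAr, ketene-bearing carbon cis to the aryloxyvinyl group | CC(=C=O)/C(O[Si](C(C)C)(C(C)C)C(C)C)=C(C(=O)OC)\C(=C\Oc1c(C)c(OC)cc(C)c1C(=O)OCc1ccccc1)C(OC)OC | intermediate (not isolated)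
23 | racemic cyclohexa-2,4-dienone: methyl 5-aryloxy-6-(dimethoxymethyl)-3-methyl-4-oxo-2-(triisopropylsilyloxy)cyclohexa-1,6-diene-1-carboxylate (keto tautomer of 24) | CC1=C(O[Si](C(C)C)(C(C)C)C(C)C)C(C(=O)OC)=C(C(OC)OC)C(Oc2c(C)c(OC)cc(C)c2C(=O)OCc2ccccc2)C1=O | intermediate (not isolated)
24 | benzyl 2-[2-(dimethoxymethyl)-6-hydroxy-3-(methoxycarbonyl)-5-methyl-4-(triisopropylsilyloxy)phenoxy]-4-methoxy-3,6-dimethylbenzoate | COC(=O)c1c(O[Si](C(C)C)(C(C)C)C(C)C)c(C)c(O)c(Oc2c(C)c(OC)cc(C)c2C(=O)OCc2ccccc2)c1C(OC)OC | intermediate (key-step product)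
25 | 2-[2-(dimethoxymethyl)-6-hydroxy-3-(methoxycarbonyl)-5-methyl-4-(triisopropylsilyloxy)phenoxy]-4-methoxy-3,6-dimethylbenzoic acid | COC(=O)c1c(O[Si](C(C)C)(C(C)C)C(C)C)c(C)c(O)c(Oc2c(C)c(OC)cc(C)c2C(=O)O)c1C(OC)OC | intermediate
26 | methyl 6-(dimethoxymethyl)-3-methoxy-1,4,9-trimethyl-11-oxo-8-(triisopropylsilyloxy)-11H-dibenzo[b,e][1,4]dioxepine-7-carboxylate | COc1cc(C)c2c(c1C)Oc1c(c(C)c(O[Si](C(C)C)(C(C)C)C(C)C)c(C(=O)OC)c1C(OC)OC)OC2=O | intermediate
27 | methyl 6-formyl-3-methoxy-1,4,9-trimethyl-11-oxo-8-(triisopropylsilyloxy)-11H-dibenzo[b,e][1,4]dioxepine-7-carboxylate | COc1cc(C)c2c(c1C)Oc1c(c(C)c(O[Si](C(C)C)(C(C)C)C(C)C)c(C(=O)OC)c1C=O)OC2=O | intermediate (not isolated)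
28 | rac-1-hydroxy-10-methoxy-5,8,11-trimethyl-4-(triisopropylsilyloxy)-1H-isobenzofuro[4,5-b][1,4]benzodioxepine-3,7-dione | COc1cc(C)c2c(c1C)Oc1c(c(C)c(O[Si](C(C)C)(C(C)C)C(C)C)c3c1C(O)OC3=O)OC2=O | intermediate
29 | (1R)-1-acetoxy-10-methoxy-5,8,11-trimethyl-4-(triisopropylsilyloxy)-1H-isobenzofuro[4,5-b][1,4]benzodioxepine-3,7-dione | COc1cc(C)c2c(c1C)Oc1c(c(C)c(O[Si](C(C)C)(C(C)C)C(C)C)c3c1[C@H](OC(C)=O)OC3=O)OC2=O | intermediate
30 | (1R)-1-acetoxy-4-hydroxy-10-methoxy-5,8,11-trimethyl-1H-isobenzofuro[4,5-b][1,4]benzodioxepine-3,7-dione | COc1cc(C)c2c(c1C)Oc1c(c(C)c(O)c3c1[C@H](OC(C)=O)OC3=O)OC2=O | intermediate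
31 | (1R)-1,4-dihydroxy-10-methoxy-5,8,11-trimethyl-1H-isobenzofuro[4,5-b][1,4]benzodioxepine-3,7-dione | COc1cc(C)c2c(c1C)Oc1c(c(C)c(O)c3c1[C@H](O)OC3=O)OC2=O | target

Total step count: 16. Longest linear sequence: 12 steps (steps 1–4, 8, 10–16, from methyl acetoacetate).

Steps most likely to fail

Step 10 (key step). The ester-bearing ketene may be diverted before the [2+2]: hetero-[4+2] through its ester carbonyl, slow capture by the bulky siloxyalkyne, or light-induced loss of the alkyne during a long irradiation. The fallback sets out from 14 and uses a smaller, more nucleophilic ynol ether with a different ring-B protecting-group endgame. The same irradiation is run with commercial 1-ethoxypropyne (rt, then 80 °C, below the retro-ene temperature of the ynol ether), which should give benzyl 2-[2-(dimethoxymethyl)-4-ethoxy-6-hydroxy-3-(methoxycarbonyl)-5-methylphenoxy]-4-methoxy-3,6-dimethylbenzoate F1. Hydrogenolysis as in step 11 should give 2-[2-(dimethoxymethyl)-4-ethoxy-6-hydroxy-3-(methoxycarbonyl)-5-methylphenoxy]-4-methoxy-3,6-dimethylbenzoic acid F2, and lactonisation as in step 12 should give methyl 6-(dimethoxymethyl)-8-ethoxy-3-methoxy-1,4,9-trimethyl-11-oxo-11H-dibenzo[b,e][1,4]dioxepine-7-carboxylate F3. BCl3 (CH2Cl2, −78 to 0 °C) should then cleave the ethyl ether chelated to the ester together with the acetal, and aqueous HCl/THF work-up should close the lactol to rac-1,4-dihydroxy-10-methoxy-5,8,11-trimethyl-1H-isobenzofuro[4,5-b][1,4]benzodioxepine-3,7-dione F4. Acylative dynamic kinetic resolution as in step 14 with one equivalent of Ac2O, which should acetylate the lactol hydroxyl in preference to the chelated, doubly ortho-substituted phenol, comes back to the route at 30.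

Step 14. The chiral acyl-transfer catalyst may discriminate poorly between the lactol enantiomers because of the aryloxy substituent next to C1, or racemisation of the lactol may be slower than its acylation. The fallback sets out from 28 and replaces catalyst control by physical resolution of a configurationally stable derivative. Non-selective acetylation (Ac2O, DMAP, Et3N, CH2Cl2) should give rac-1-acetoxy-10-methoxy-5,8,11-trimethyl-4-(triisopropylsilyloxy)-1H-isobenzofuro[4,5-b][1,4]benzodioxepine-3,7-dione F5. Preparative chromatography on a chiral stationary phase (SFC) separates it into 29 and its enantiomer, (1S)-1-acetoxy-10-methoxy-5,8,11-trimethyl-4-(triisopropylsilyloxy)-1H-isobenzofuro[4,5-b][1,4]benzodioxepine-3,7-dione F6, which mild aqueous acid hydrolysis returns to 28 for recycling. The fallback comes back to the route at 29.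

Step 4. Methoxide may be lost by β-elimination from the enolate before formylation, or sulfonylation may occur at the ketone oxygen of the ambident enolate. The fallback sets out from 5 and introduces the extra carbon without a strong base. Condensation with tert-butoxybis(dimethylamino)methane (toluene, 50 °C) should give methyl (4E)-2-diazo-4-(dimethoxymethyl)-5-(dimethylamino)-3-oxopent-4-enoate F7. Cold aqueous LiOH in THF should exchange the amino group for oxide (vinylogous amide hydrolysis), which comes back to the route at 8; after drying, 8 is tosylated to 9 as in step 4.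

Further compounds
F1 | step 10 | benzyl 2-[2-(dimethoxymethyl)-4-ethoxy-6-hydroxy-3-(methoxycarbonyl)-5-methylphenoxy]-4-methoxy-3,6-dimethylbenzoate | CCOc1c(C)c(O)c(Oc2c(C)c(OC)cc(C)c2C(=O)OCc2ccccc2)c(C(OC)OC)c1C(=O)OC
F2 | step 10 | 2-[2-(dimethoxymethyl)-4-ethoxy-6-hydroxy-3-(methoxycarbonyl)-5-methylphenoxy]-4-methoxy-3,6-dimethylbenzoic acid | CCOc1c(C)c(O)c(Oc2c(C)c(OC)cc(C)c2C(=O)O)c(C(OC)OC)c1C(=O)OC
F3 | step 10 | methyl 6-(dimethoxymethyl)-8-ethoxy-3-methoxy-1,4,9-trimethyl-11-oxo-11H-dibenzo[b,e][1,4]dioxepine-7-carboxylate | COc1cc(C)c2c(c1C)Oc1c(c(C)c(OCC)c(C(=O)OC)c1C(OC)OC)OC2=O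
F4 | step 10 | rac-1,4-dihydroxy-10-methoxy-5,8,11-trimethyl-1H-isobenzofuro[4,5-b][1,4]benzodioxepine-3,7-dione | COc1cc(C)c2c(c1C)Oc1c(c(C)c(O)c3c1C(O)OC3=O)OC2=O
F5 | step 14 | rac-1-acetoxy-10-methoxy-5,8,11-trimethyl-4-(triisopropylsilyloxy)-1H-isobenzofuro[4,5-b][1,4]benzodioxepine-3,7-dione | COc1cc(C)c2c(c1C)Oc1c(c(C)c(O[Si](C(C)C)(C(C)C)C(C)C)c3c1C(OC(C)=O)OC3=O)OC2=O
F6 | step 14 | (1S)-1-acetoxy-10-methoxy-5,8,11-trimethyl-4-(triisopropylsilyloxy)-1H-isobenzofuro[4,5-b][1,4]benzodioxepine-3,7-dione | COc1cc(C)c2c(c1C)Oc1c(c(C)c(O[Si](C(C)C)(C(C)C)C(C)C)c3c1[C@@H](OC(C)=O)OC3=O)OC2=O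
F7 | step 4 | methyl (4E)-2-diazo-4-(dimethoxymethyl)-5-(dimethylamino)-3-oxopent-4-enoate | COC(=O)C(=[N+]=[N-])C(=O)/C(=C/N(C)C)C(OC)OC
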